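## Retrosynthetic overview

1. The three esters and the free C15 alcohol come last. They are set on the 6β,7α-diol, which comes from the 8-en-6-one 22 by C7 enolate hydroxylation and α-face reduction of C6. The side chain (C11–C16) enters by Negishi coupling at C9.
2. Ring B oxidation pattern: the 6-oxo enol triflate 15 comes from the 7-ene-6,9-dione 13, made by γ-oxidation of enone 12. The 2α-acetate of 12 is the Baeyer–Villiger product of a 2α-acetyl group.
3. Key disconnection C3–C4: trans-decalin 11 comes from the monocyclic dienone 9 by a hydrogen-atom-transfer-initiated 6-endo radical cyclization. The C5 isopropenyl group gives the C4 radical and the CH2 terminus of a C2-acetyl-substituted alkene is C3.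
4. Dienone 9 comes from (R)-carvone by methylation, anti-selective 2-bromoallylation at the future C10 and Stille acylvinylation. Ring B is taken from the chiral pool; ring A is closed in step 4.
5. Enabling feature: C4 of ring A is a quaternary carbon with two methyl groups next to the ring-fusion CH (C5) of ring B, so it is the Markovnikov carbon of an isopropenyl group. C2 bears an oxygen that can be traced back to an acetyl group, which makes C3 the terminus of a radical acceptor.

Key step: step 4

Remark: labdane numbering is used for all bicyclic compounds (α = face opposite to the C10 methyl group), and ketone 3 is carried on with its C6 epimer because that centre is re-enolized in step 2.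

## Route

Step 1
Reactants: 1 (R)-carvone
Product: 3 trans-6-methylcarvone, via lithium dienolate 2 (not isolated)
Conditions: LiN(i-Pr)2, THF, –78 °C; then MeI, –78 → 0 °C
Reagents that add atoms: iodomethane, CI
Why: Kinetic α'-deprotonation of carvone and C-methylation of the cross-conjugated dienolate (enolate alkylation) is standard, and the configuration of the new centre does not matter because it is enolized again in step 2.

Step 2
Reactants: 3 trans-6-methylcarvone; 4 2,3-dibromoprop-1-ene
Product: 6 6-(2-bromoallyl)-6-methylcarvone (methyl cis and bromoallyl trans to the isopropenyl group), via lithium dienolate 5 (not isolated)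
Conditions: LiN(i-Pr)2, THF, –78 → –20 °C; then 4, DMPU, –78 °C → rt
Reagents that add atoms: none
Why: Enolate alkylation with the allylic bromide should occur on the face anti to the neighbouring isopropenyl group, which sets the quaternary centre (future C10) with the methyl group cis and the C1 arm trans to the future C4 arm, as a trans-decalin needs.

Step 3
Reactants: 6 6-(2-bromoallyl)-6-methylcarvone; 7 tributyl(1-ethoxyvinyl)stannane
Product: 9 6-(2-methylene-3-oxobutyl)-6-methylcarvone, via 2-ethoxydiene 8 (not isolated)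
Conditions: Pd(PPh3)4 (5 mol %), CuI (10 mol %), DMF, 60 °C; then 1 M HCl, THF, 0 °C
Reagents that add atoms: water, O
Why: Stille coupling of a 1,1-disubstituted vinyl bromide with the α-ethoxyvinyl stannane followed by enol ether hydrolysis is the standard conversion of a vinyl halide into a vinyl methyl ketone, and CuI speeds up transmetalation so that coupling should outrun Heck-type side reactions.

Step 4
Reactants: 9 6-(2-methylene-3-oxobutyl)-6-methylcarvone
Product: 11 2α-acetyl-4,4,8,10β-tetramethyl-trans-decal-7-en-9-one, via 2β-acetyl epimer 10 (not isolated)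
Conditions: Fe(acac)3 (30 mol %), PhSiH3 (2.5 equiv, slow addition), EtOH/ethylene glycol 5:1, 0.01 M, 60 °C; then DBU (0.3 equiv), CH2Cl2, rt
Reagents that add atoms: none
Why: Fe(acac)3 and PhSiH3 in ethanol generate an iron hydride that transfers a hydrogen atom to the CH2 terminus of the electron-rich isopropenyl group; the tertiary C4 radical adds to the unsubstituted CH2 terminus (C3) of the α-substituted vinyl ketone, and the α-keto radical at C2 is reduced to an iron enolate and protonated by ethanol. The closest known reaction type is the iron-hydride-initiated reductive olefin coupling (radical Giese addition) in its intramolecular form on carvone-derived dienes. Ring A closes in the 6-endo-trig mode, because 5-exo attack would have to occur at the fully substituted, acyl-bearing carbon C2 and is disfavoured by both sterics and polarity. C4 becomes the quaternary gem-dimethyl carbon (one methyl arises from the alkene CH2); C5 and C10 are already fixed, and because the two reacting arms are trans-diequatorial on ring B the ring fusion can only be trans. The new stereocenter C2 is set under thermodynamic control by the DBU equilibration, which places the acetyl group equatorial (2α), away from the syn-axial C10 and 4β methyl groups. The step needs hydrogen-atom transfer to the isopropenyl group in preference to the two enone C=C bonds and ring closure faster than reduction of the radical; the first is secured by the preference of metal hydrides for electron-rich 1,1-disubstituted alkenes, the second by matched polarity, the pre-organized arms and a low hydride concentration.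

Step 5
Reactants: 11 2α-acetyl-4,4,8,10β-tetramethyl-trans-decal-7-en-9-one
Product: 12 2α-acetoxy-4,4,8,10β-tetramethyl-trans-decal-7-en-9-one
Conditions: mCPBA (2 equiv), NaHCO3, CH2Cl2, 0 °C → rt
Reagents that add atoms: 3-chloroperbenzoic acid, OOC(=O)c1cccc(Cl)c1
Why: Baeyer–Villiger oxidation of the methyl ketone with migration of the secondary ring carbon (retention at C2) should give the 2α-acetate directly, while the conjugated, hindered C9 carbonyl and its electron-poor alkene react far more slowly with the peracid.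

Step 6
Reactants: 12 2α-acetoxy-4,4,8,10β-tetramethyl-trans-decal-7-en-9-one
Product: 13 2α-acetoxy-4,4,8,10β-tetramethyl-trans-decal-7-ene-6,9-dione
Conditions: Pd(OH)2 on carbon (5 mol %), t-BuOOH (5 equiv), K2CO3 (0.25 equiv), CH2Cl2, 4 °C → rt
Reagents that add atoms: tert-butyl hydroperoxide, CC(C)(C)OO
Why: Palladium-catalysed peroxide oxidation of α,β-enones at the γ-methylene (enone to 1,4-enedione) should place the C6 carbonyl, C6 being the only γ-CH2 of the enone; the ring fusion stays trans.

Step 7
Reactants: 13 2α-acetoxy-4,4,8,10β-tetramethyl-trans-decal-7-ene-6,9-dione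
Product: 15 2α-acetoxy-4,4,8,10β-tetramethyl-6-oxo-trans-decal-8-en-9-yl trifluoromethanesulfonate, via lithium enolate 14 (not isolated)
Conditions: LiBH(s-Bu)3 (1.05 equiv), THF, –78 °C; then PhNTf2, –78 → 0 °C
Reagents that add atoms: N-phenylbis(trifluoromethanesulfonimide), O=S(=O)(N(c1ccccc1)S(=O)(=O)C(F)(F)F)C(F)(F)F
Why: Conjugate reduction by the bulky hydride at the unsubstituted alkene carbon C7 should give the C9 enolate regiospecifically, and O-sulfonylation in situ (conjugate reduction–enolate triflation) fixes the tetrasubstituted C8=C9 bond and leaves the C6 ketone free.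

Step 8
Reactants: 16 (E)-3-methylpent-2-en-4-yn-1-ol
Product: 17 (E)-tert-butyldimethyl[(3-methylpent-2-en-4-yn-1-yl)oxy]silane
Conditions: TBSCl, imidazole, CH2Cl2, 0 °C → rt
Reagents that add atoms: tert-butyldimethylsilyl chloride, CC(C)(C)[Si](C)(C)Cl
Why: Silylation of a primary allylic alcohol is routine and the silyl ether survives every later step up to the final fluoride treatment.

Step 9
Reactants: 17 (E)-tert-butyldimethyl[(3-methylpent-2-en-4-yn-1-yl)oxy]silane
Product: 18 (E)-tert-butyldimethyl[(3-methylpenta-2,4-dien-1-yl)oxy]silane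
Conditions: H2 (1 atm), Pd on CaCO3 poisoned with Pb(OAc)2, quinoline, hexane, rt
Reagents that add atoms: none
Why: Semihydrogenation of the terminal alkyne over poisoned palladium should stop at the diene without touching the trisubstituted (E)-alkene.

Step 10
Reactants: 18 (E)-tert-butyldimethyl[(3-methylpenta-2,4-dien-1-yl)oxy]silane
Product: 20 (E)-tert-butyl[(5-iodo-3-methylpent-2-en-1-yl)oxy]dimethylsilane, via B-alkyl-9-BBN adduct 19 (not isolated)
Conditions: 9-borabicyclo[3.3.1]nonane, THF, 0 °C → rt; then NaOMe, I2, MeOH, 0 °C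
Reagents that add atoms: iodine, II
Why: Anti-Markovnikov hydroboration with the bulky borane should take place only at the terminal vinyl group, and base-induced iodinolysis of the primary alkylborane gives the homoallylic iodide with the (E)-alkene intact.

Step 11
Reactants: 15 2α-acetoxy-4,4,8,10β-tetramethyl-6-oxo-trans-decal-8-en-9-yl trifluoromethanesulfonate; 20 (E)-tert-butyl[(5-iodo-3-methylpent-2-en-1-yl)oxy]dimethylsilane
Product: 22 2α-acetoxy-15-(tert-butyldimethylsilyloxy)labda-8,13E-dien-6-one, via alkylzinc iodide 21 (not isolated)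
Conditions: 20, Zn dust, LiCl, THF, 40 °C; then 15, PdCl2(dppf) (5 mol %), THF/NMP, 50 °C
Reagents that add atoms: none
Why: Negishi sp3–sp2 coupling of a primary alkylzinc with a tetrasubstituted cyclohexenyl triflate next to a quaternary carbon has close analogy in 2,6,6-trimethylcyclohexenyl triflates, tolerates ketone, acetate and silyl ether, and runs without base so that the β,γ-unsaturated ketone should not isomerize.

Step 12
Reactants: 22 2α-acetoxy-15-(tert-butyldimethylsilyloxy)labda-8,13E-dien-6-one
Product: 24 2α-acetoxy-7α-hydroxy-15-(tert-butyldimethylsilyloxy)labda-8,13E-dien-6-one, via potassium dienolate 23 (not isolated)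
Conditions: KN(SiMe3)2 (1.1 equiv), THF, –78 °C; then 2-(phenylsulfonyl)-3-phenyloxaziridine, –78 °C; AcOH quench
Reagents that add atoms: 2-(phenylsulfonyl)-3-phenyloxaziridine, O=S(=O)(N1OC1c1ccccc1)c1ccccc1
Why: Kinetic deprotonation at the doubly activated C7 gives the linear dienolate, whose hydroxylation (enolate oxidation with an N-sulfonyloxaziridine) should occur at the α-carbon C7 from the α-face, opposite to the axial C10 and 4β methyl groups, while γ-attack at the fully substituted C9 is blocked.

Step 13
Reactants: 24 2α-acetoxy-7α-hydroxy-15-(tert-butyldimethylsilyloxy)labda-8,13E-dien-6-one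
Product: 25 2α-acetoxy-15-(tert-butyldimethylsilyloxy)labda-8,13E-diene-6β,7α-diol
Conditions: NaBH4, CeCl3·7H2O, MeOH, –40 °C
Reagents that add atoms: none
Why: In this Luche-type 1,2-reduction the hydride should reach C6 from the α-face, because the β-face is shielded by the two 1,3-diaxial methyl groups (C10 and 4β), which gives the axial 6β-alcohol and so the trans-diaxial diol.

Step 14
Reactants: 25 2α-acetoxy-15-(tert-butyldimethylsilyloxy)labda-8,13E-diene-6β,7α-diol
Product: 26 2α,7α-diacetoxy-15-(tert-butyldimethylsilyloxy)labda-8,13E-dien-6β-ol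
Conditions: Ac2O (1.2 equiv), pyridine, DMAP (5 mol %), CH2Cl2, 0 °C
Reagents that add atoms: acetic anhydride, CC(=O)OC(C)=O
Why: The allylic 7α-hydroxyl is far more accessible than the 6β-hydroxyl flanked by two syn-axial methyl groups, so limited anhydride should acetylate C7 only (selective acylation of the less hindered alcohol).

Step 15
Reactants: 26 2α,7α-diacetoxy-15-(tert-butyldimethylsilyloxy)labda-8,13E-dien-6β-ol
Product: 27 2α,7α-diacetoxy-6β-(3-methylbutanoyloxy)-15-(tert-butyldimethylsilyloxy)labda-8,13E-diene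
Conditions: 3-methylbutanoic anhydride (5 equiv), DMAP (2 equiv), Et3N, toluene, 60 °C
Reagents that add atoms: 3-methylbutanoic anhydride, CC(C)CC(=O)OC(=O)CC(C)C
Why: DMAP-catalysed acylation with excess anhydride at raised temperature should esterify the hindered axial alcohol, and acetyl migration from O7 is not possible across the trans-diaxial diol.

Step 16
Reactants: 27 2α,7α-diacetoxy-6β-(3-methylbutanoyloxy)-15-(tert-butyldimethylsilyloxy)labda-8,13E-diene
Product: 28 2α,7α-diacetoxy-6β-(3-methylbutanoyloxy)labda-8,13E-dien-15-ol (CNP0257091.1)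
Conditions: HF·pyridine, pyridine, THF, 0 °C
Reagents that add atoms: none
Why: Buffered fluoride should cleave the primary allylic silyl ether without touching the three esters or ionizing the allylic acetate.

## Compound list

1 | (R)-carvone, (5R)-2-methyl-5-(prop-1-en-2-yl)cyclohex-2-en-1-one | CC(=C)[C@@H]1CC=C(C)C(=O)C1 | starting material
2 | lithium dienolate of carvone (C6 deprotonated) | [Li+].CC(=C)[C@@H]1CC=C(C)C([O-])=C1 | intermediate
3 | trans-6-methylcarvone (6-methyl trans to the 5-isopropenyl group; used with its C6 epimer) | CC(=C)[C@@H]1CC=C(C)C(=O)[C@H]1C | intermediate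
4 | 2,3-dibromoprop-1-ene | BrCC(Br)=C | starting material
5 | lithium dienolate of 3 | [Li+].CC(=C)[C@@H]1CC=C(C)C([O-])=C1C | intermediate
6 | 6-(2-bromoprop-2-en-1-yl)-2,6-dimethyl-5-(prop-1-en-2-yl)cyclohex-2-en-1-one (6-methyl cis, bromoallyl trans to isopropenyl) | CC(=C)[C@@H]1CC=C(C)C(=O)[C@@]1(C)CC(Br)=C | intermediate
7 | tributyl(1-ethoxyvinyl)stannane | CCCC[Sn](CCCC)(CCCC)C(=C)OCC | starting material
8 | 6-(3-ethoxy-2-methylenebut-3-en-1-yl) analogue of 6 (2-ethoxydiene) | CC(=C)[C@@H]1CC=C(C)C(=O)[C@@]1(C)CC(=C)C(=C)OCC | intermediate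
9 | 6-(2-methylene-3-oxobutyl)-2,6-dimethyl-5-(prop-1-en-2-yl)cyclohex-2-en-1-one (configuration as in 6) | CC(=C)[C@@H]1CC=C(C)C(=O)[C@@]1(C)CC(=C)C(C)=O | intermediate
10 | 2β-acetyl (axial) epimer of 11 | CC(=O)[C@@H]1CC(C)(C)[C@@H]2CC=C(C)C(=O)[C@@]2(C)C1 | intermediate
11 | 2α-acetyl-4,4,8,10β-tetramethyl-trans-decal-7-en-9-one (5α-H) | CC(=O)[C@H]1CC(C)(C)[C@@H]2CC=C(C)C(=O)[C@@]2(C)C1 | intermediate
12 | 2α-acetoxy-4,4,8,10β-tetramethyl-trans-decal-7-en-9-one | CC(=O)O[C@H]1CC(C)(C)[C@@H]2CC=C(C)C(=O)[C@@]2(C)C1 | intermediate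
13 | 2α-acetoxy-4,4,8,10β-tetramethyl-trans-decal-7-ene-6,9-dione | CC(=O)O[C@H]1CC(C)(C)[C@@H]2C(=O)C=C(C)C(=O)[C@@]2(C)C1 | intermediate
14 | lithium C9 enolate (C8=C9) of the 6-oxo compound | [Li+].CC(=O)O[C@H]1CC(C)(C)[C@@H]2C(=O)CC(C)=C([O-])[C@@]2(C)C1 | intermediate
15 | 2α-acetoxy-4,4,8,10β-tetramethyl-6-oxo-trans-decal-8-en-9-yl trifluoromethanesulfonate | CC(=O)O[C@H]1CC(C)(C)[C@@H]2C(=O)CC(C)=C(OS(=O)(=O)C(F)(F)F)[C@@]2(C)C1 | intermediate
16 | (E)-3-methylpent-2-en-4-yn-1-ol | C#C/C(C)=C/CO | starting material
17 | (E)-tert-butyldimethyl[(3-methylpent-2-en-4-yn-1-yl)oxy]silane | C#C/C(C)=C/CO[Si](C)(C)C(C)(C)C | intermediate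
18 | (E)-tert-butyldimethyl[(3-methylpenta-2,4-dien-1-yl)oxy]silane | C=C/C(C)=C/CO[Si](C)(C)C(C)(C)C | intermediate
19 | 9-[(E)-5-(tert-butyldimethylsilyloxy)-3-methylpent-3-en-1-yl]-9-borabicyclo[3.3.1]nonane | CC(C)(C)[Si](C)(C)OC/C=C(\C)CCB1C2CCCC1CCC2 | intermediate
20 | (E)-tert-butyl[(5-iodo-3-methylpent-2-en-1-yl)oxy]dimethylsilane | CC(C)(C)[Si](C)(C)OC/C=C(\C)CCI | intermediate
21 | [(E)-5-(tert-butyldimethylsilyloxy)-3-methylpent-3-en-1-yl]zinc iodide | CC(C)(C)[Si](C)(C)OC/C=C(\C)CC[Zn]I | intermediate
22 | 2α-acetoxy-15-(tert-butyldimethylsilyloxy)labda-8,13E-dien-6-one | CC(=O)O[C@H]1CC(C)(C)[C@@H]2C(=O)CC(C)=C(CC/C(C)=C/CO[Si](C)(C)C(C)(C)C)[C@@]2(C)C1 | intermediate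
23 | potassium dienolate of 22 (O–C6=C7–C8=C9) | [K+].CC(=O)O[C@H]1CC(C)(C)[C@@H]2C([O-])=CC(C)=C(CC/C(C)=C/CO[Si](C)(C)C(C)(C)C)[C@@]2(C)C1 | intermediate
24 | 2α-acetoxy-7α-hydroxy-15-(tert-butyldimethylsilyloxy)labda-8,13E-dien-6-one | CC(=O)O[C@H]1CC(C)(C)[C@@H]2C(=O)[C@@H](O)C(C)=C(CC/C(C)=C/CO[Si](C)(C)C(C)(C)C)[C@@]2(C)C1 | intermediate
25 | 2α-acetoxy-15-(tert-butyldimethylsilyloxy)labda-8,13E-diene-6β,7α-diol | CC(=O)O[C@H]1CC(C)(C)[C@@H]2[C@H](O)[C@@H](O)C(C)=C(CC/C(C)=C/CO[Si](C)(C)C(C)(C)C)[C@@]2(C)C1 | intermediate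
26 | 2α,7α-diacetoxy-15-(tert-butyldimethylsilyloxy)labda-8,13E-dien-6β-ol | CC(=O)O[C@H]1CC(C)(C)[C@@H]2[C@H](O)[C@@H](OC(C)=O)C(C)=C(CC/C(C)=C/CO[Si](C)(C)C(C)(C)C)[C@@]2(C)C1 | intermediate
27 | 2α,7α-diacetoxy-6β-(3-methylbutanoyloxy)-15-(tert-butyldimethylsilyloxy)labda-8,13E-diene | CC(=O)O[C@H]1CC(C)(C)[C@@H]2[C@H](OC(=O)CC(C)C)[C@@H](OC(C)=O)C(C)=C(CC/C(C)=C/CO[Si](C)(C)C(C)(C)C)[C@@]2(C)C1 | intermediate
28 | 2α,7α-diacetoxy-6β-(3-methylbutanoyloxy)labda-8,13E-dien-15-ol (2S,5S,6S,7S,10S; CNP0257091.1) | CC(=O)O[C@H]1CC(C)(C)[C@@H]2[C@H](OC(=O)CC(C)C)[C@@H](OC(C)=O)C(C)=C(CC/C(C)=C/CO)[C@@]2(C)C1 | target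

## Step count and risks

Total step count: 16. Longest linear sequence: 13 steps (steps 1–7 and 11–16 from 1); the side-chain iodide 20 takes 3 steps (8–10).

The three steps most likely to fail:

1. Step 7. The hydride may be delivered with the wrong regiochemistry or to a carbonyl group, and the C9 enolate may equilibrate towards C6 before O-sulfonylation. The fallback brings in the C6 oxygen at the alcohol level, so that reduction–triflation is run on a simple enone; it also bypasses step 6. It sets out from enone 12. Soft enolization (TBSOTf, Et3N, CH2Cl2) should give the silyl dienol ether F1. Vinylogous Rubottom oxidation (dimethyldioxirane, acetone, –78 °C) should give the 6-hydroxy enone F2, whose C6 configuration is immaterial. Silylation (TESCl, imidazole) gives the triethylsilyl ether F3. LiBH(s-Bu)3 followed by PhNTf2 gives the enol triflate F4. HF·pyridine removes the triethylsilyl group to give the alcohol F5, and Dess–Martin oxidation returns to the route at triflate 15.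

2. Step 11. Oxidative addition and transmetalation at the tetrasubstituted triflate next to the quaternary C10 may be slow, so that β-hydride elimination or protodemetalation of the alkylzinc takes over. The fallback forms the C9–C11 bond by carbonyl addition. It sets out from enedione 13 and uses iodide 20. Compound 13 is first converted into its C6 dienolate with LiN(SiMe3)2 (1 equiv, THF, –78 °C), which leaves C9 as the only electrophilic carbonyl. The organocerium reagent made from 20 (t-BuLi, then CeCl3, THF, –78 °C) should add to C9 and give, after protonation, the γ-hydroxy enone F6. SmI2 (THF/MeOH, –78 °C) then removes the C9 hydroxyl reductively with protonation of the dienolate at C7, which returns to the route at ketone 22.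

3. Step 4. The tertiary radical may be reduced, or hydrogen-atom transfer may occur at the acceptor alkene, before ring closure. The fallback closes the same C3–C4 bond by a cationic annulation terminated by the vinyl halide. It sets out from bromide 6. HCO2H (40 °C, then aqueous work-up) protonates the isopropenyl group, the C4 cation is captured by the CH2 terminus of the 2-bromoallyl group, and hydrolysis of the α-bromo cation should give the 2,9-diketone F7. NaBH4 (MeOH, –78 °C) should reduce only the saturated C2 ketone, from the α-face, to the axial 2β-alcohol F8. Mitsunobu inversion with acetic acid (PPh3, DIAD, toluene) returns to the route at acetate 12.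

Further compounds
F1 | step 7 | 2α-acetoxy-9-(tert-butyldimethylsilyloxy)-4,4,8,10β-tetramethyl-trans-decal-6,8-diene | CC(=O)O[C@H]1CC(C)(C)[C@@H]2C=CC(C)=C(O[Si](C)(C)C(C)(C)C)[C@@]2(C)C1
F2 | step 7 | 2α-acetoxy-6-hydroxy-4,4,8,10β-tetramethyl-trans-decal-7-en-9-one (C6 epimers) | CC(=O)O[C@H]1CC(C)(C)[C@@H]2C(O)C=C(C)C(=O)[C@@]2(C)C1
F3 | step 7 | 2α-acetoxy-6-(triethylsilyloxy)-4,4,8,10β-tetramethyl-trans-decal-7-en-9-one | CC(=O)O[C@H]1CC(C)(C)[C@@H]2C(O[Si](CC)(CC)CC)C=C(C)C(=O)[C@@]2(C)C1
F4 | step 7 | 2α-acetoxy-6-(triethylsilyloxy)-4,4,8,10β-tetramethyl-trans-decal-8-en-9-yl trifluoromethanesulfonate | CC(=O)O[C@H]1CC(C)(C)[C@@H]2C(O[Si](CC)(CC)CC)CC(C)=C(OS(=O)(=O)C(F)(F)F)[C@@]2(C)C1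
F5 | step 7 | 2α-acetoxy-6-hydroxy-4,4,8,10β-tetramethyl-trans-decal-8-en-9-yl trifluoromethanesulfonate | CC(=O)O[C@H]1CC(C)(C)[C@@H]2C(O)CC(C)=C(OS(=O)(=O)C(F)(F)F)[C@@]2(C)C1
F6 | step 11 | 2α-acetoxy-9-hydroxy-15-(tert-butyldimethylsilyloxy)labda-7,13E-dien-6-one (C9 epimers) | CC(=O)O[C@H]1CC(C)(C)[C@@H]2C(=O)C=C(C)C(O)(CC/C(C)=C/CO[Si](C)(C)C(C)(C)C)[C@@]2(C)C1
F7 | step 4 | 4,4,8,10β-tetramethyl-trans-decal-7-ene-2,9-dione | O=C1CC(C)(C)[C@@H]2CC=C(C)C(=O)[C@@]2(C)C1
F8 | step 4 | 2β-hydroxy-4,4,8,10β-tetramethyl-trans-decal-7-en-9-one | O[C@@H]1CC(C)(C)[C@@H]2CC=C(C)C(=O)[C@@]2(C)C1
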